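All runs are calculated with made-up constants, and the scatter is random.

What is left over of the solid substrate pays for one more row of flasks, so we must decide which reagent charges go in and how strictly the stop time has to be kept.

| flask | solid substrate | reagent | remark | time |
|---|---|---|---|---|
| elm | 0.074 M | 0.53 equiv | run made earlier |  |
| larch | 0.074 M | 1.1 equiv | run made earlier |  |
| birch | 0.074 M | 3 equiv | run made earlier |  |
| west | 0.074 M | 0.500 equiv |  | 6.0 min |
| north-west | 0.074 M | 0.800 equiv |  | 6.0 min |
| south-east | 0.074 M | 1.20 equiv |  | 6.0 min |
| south-west | 0.074 M | 1.50 equiv |  | 6.0 min |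
| south | 0.074 M | 2.50 equiv |  | 6.0 min |

- elm (time / min: target / %): 0.500: 0.5; 1.50: 0; 3.00: 0.7; 4.00: 1.1; 6.00: 3.7
- larch (time / min: target / %): 0.500: 0.2; 1.50: 0; 3.00: 0.4; 4.00: 1.7; 6.00: 4.9
- birch (time / min: target / %): 0.500: 0.1; 1.50: 0.3; 3.00: 0.7; 4.00: 2.1; 6.00: 4.1

(readings scatter by 0.3 percentage points)

- solid substrate is a solid; its amount is given per volume of the solution
- at the start none of the solid substrate is in solution
- "hardly changes" means that all values lie within two and a half points (for a concentration: within two and a half percent of the largest)

- [target] at the end for west, north-west, south-east, south-west, south, in this order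
- the shape of the row from first to last (rises, then falls / falls, then rises / rises all the way / hardly changes / falls all the way)

1. In the larch run the target appears late: it reads 0.4 % at 3.00 min, 1.7 % at 4.00 min and 4.9 % at 6.00 min.

2. From the last two larch readings we reckon 1.31 min. This is the doubling time of the target: the gap between two readings, times the logarithm of two, divided by the logarithm of their ratio. As a reading it carries their scatter.

3. Now we price the reagent in doublings. Going from the elm charge to the larch charge multiplies the last reading by 1.32. That is 0.405 of a doubling, or 0.531 min of waiting, which is less than one doubling time. The gap between these two readings is 2.83 times the scatter of a difference, so it can be seen.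

4. We therefore keep the reagent row as planned and hold every stop strictly at 6.0 min. Our own reckoning puts the row near 0.00274 M at the low end and 0.00363 M in the middle, then lower again, towards 0.00303 M.

5. The forecast gives 0.0027 M, 0.0033 M, 0.0036 M, 0.0035 M and 0.0031 M, with the shape "rises, then falls". In its words: “I expect a shallow maximum near 1.2 equiv, perhaps from reagent also consuming the target.”

6. The flasks give 0.00250 M, 0.00320 M, 0.00363 M, 0.00373 M and 0.00351 M, with the shape "rises, then falls".

    reagent + intermediate C → intermediate D (k = 0.0905 M⁻¹ s⁻¹)
    intermediate D ⇌ intermediate E (K = 3.77, k = 0.0113 s⁻¹)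
    starting material ⇌ intermediate B (K = 1.10, k = 0.0846 s⁻¹)
    intermediate A → intermediate C (k = 0.0347 s⁻¹)
    solid substrate ⇌ starting material, rate k5*(cs5 - [starting material]) while solid is left; crystals form when [starting material] > cs5 (solubility = 27.0 mM, k = 0.00487 s⁻¹)
    intermediate C → target (k = 0.00253 s⁻¹)
    starting material + reagent → intermediate A (k = 0.172 M⁻¹ s⁻¹)

7. The forecast stands within its margin, and the row turns at 1.6 equiv. In west the target goes from 0.584 % at 3.00 min to 3.38 % at 6.00 min, a doubling time of 1.18 min. From west to south-west the row gains 0.577 of a doubling, less than one, which is 0.681 min of west's growth. North-west goes from 0.811 % to 4.32 % over the same stretch, a doubling time of 1.24 min.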